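**Retrosynthetic overview**

1. Ether carbon–oxygen bond: 2,4,6-trihydroxybenzophenone 1 and carbonate 2 are joined at the para oxygen to give aryl 1,1-dimethylallyl ether 3. This oxygen later blocks the wrong lactone closure and carries the future prenyl group.
2. Lactone carbon–oxygen bond (key step, new): 3 and benzylidene Meldrum's acid 4 give, through the configurationally labile adduct 5 and lactone acid 6, the (R)-dihydrocoumarin 7. The ring-closing acylation fixes C4.
3. C6–prenyl bond: an oxygen-to-carbon [3,3] shift in 7 gives target 8, (R)-8-benzoyl-5,7-dihydroxy-6-prenyl-4-phenylchroman-2-one.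
4. Read backwards: 8 ⇒ 7 ⇒ 3 + 4 ⇒ 1 + 2. Both benzene rings are bought; the lactone ring (step 2) is the only ring formed.

Assumptions: 2 and 4 are bought as catalogue chemicals (each is otherwise one operation, from 2-methylbut-3-en-2-ol and Boc2O, or from benzaldehyde and Meldrum's acid); the pseudo-enantiomer of the step 2 catalyst that gives the (R) series (quinidine- or quinine-derived; same formula, C32H28F6N4O3) is to be established on the first run.

**Step 1**
Reactants: 1 2,4,6-trihydroxybenzophenone; 2 tert-butyl (2-methylbut-3-en-2-yl) carbonate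
Product: 3 [2,6-dihydroxy-4-(2-methylbut-3-en-2-yloxy)phenyl](phenyl)methanone
Conditions: Pd(PPh3)4 (2 mol %), 2 (1.05 equiv), THF, 4 Å MS, 0 °C, 2 h
Reagents that add atoms: none
Why: Tsuji–Trost O-allylation: the tert-butoxide released from 2 deprotonates the para hydroxyl (the most acidic, and the only one not hydrogen-bonded to the ketone), and the phenoxide attacks the 1,1-dimethylallyl palladium complex at its tertiary end at 0 °C to give the kinetic branched ether.

**Step 2**
Reactants: 3 [2,6-dihydroxy-4-(2-methylbut-3-en-2-yloxy)phenyl](phenyl)methanone (1.2 equiv); 4 5-benzylidene-2,2-dimethyl-1,3-dioxane-4,6-dione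
Product: 7 (R)-8-benzoyl-7-hydroxy-5-(2-methylbut-3-en-2-yloxy)-4-phenylchroman-2-one, via Michael adduct 5 (not isolated), via lactone acid 6 (not isolated)
Conditions: 3-[[3,5-bis(trifluoromethyl)phenyl]amino]-4-[(6′-methoxycinchonan-9-yl)amino]cyclobut-3-ene-1,2-dione (C32H28F6N4O3, 20 mol %; the 9-epi-quinidine or 9-epi-quinine form, as required for (R)-7), 1,2-dichloroethane, −20 to 20 °C, 48 h; then 50 °C, 4 h
Reagents that add atoms: none
Why: Proposed new method: a dynamic kinetic asymmetric lactonization in which the ring-closing carbon–oxygen bond selects the configuration at C4. The aryl–C4 bond forms by conjugate addition of the phenolate carbon of 3 to 4, but adduct 5 should racemise under the amine, because a phenolate oxygen ortho or para to the benzylic carbon can expel the Meldrum's acid anion (pKa about 5) as a quinone methide and take it back. The quinuclidinium–squaramide pair binds the dioxanedione carbonyls and is expected to deliver the ortho hydroxyl to one carbonyl of the (R)-adduct faster than of the (S)-adduct. Loss of acetone makes the acylation irreversible. The para oxygen is blocked as the ether, so only the hydroxyl next to the benzoyl group can close. Lactone acid 6 loses CO2 as its ammonium salt on warming and returns the amine. Closest known reaction types: the racemic amine- or Yb(OTf)3-mediated annulation of electron-rich phenols with alkylidene Meldrum's acids, and the dynamic kinetic alcoholysis of azlactones by amine/hydrogen-bond-donor catalysts.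

**Step 3**
Reactants: 7 (R)-8-benzoyl-7-hydroxy-5-(2-methylbut-3-en-2-yloxy)-4-phenylchroman-2-one
Product: 8 (R)-8-benzoyl-5,7-dihydroxy-6-(3-methylbut-2-en-1-yl)-4-phenylchroman-2-one
Conditions: PhMe, 120 °C (sealed tube), 8 h
Reagents that add atoms: none
Why: Aromatic Claisen rearrangement: the [3,3] shift can end only at C6, the one unsubstituted carbon ortho to the ether oxygen, enolisation returns the 5-hydroxyl, and the neutral thermal conditions leave the lactone and the C4 centre untouched.

**Compound list**

1 | 2,4,6-trihydroxybenzophenone | O=C(c1ccccc1)c1c(O)cc(O)cc1O | starting material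
2 | tert-butyl (2-methylbut-3-en-2-yl) carbonate | C=CC(C)(C)OC(=O)OC(C)(C)C | starting material
3 | [2,6-dihydroxy-4-(2-methylbut-3-en-2-yloxy)phenyl](phenyl)methanone | C=CC(C)(C)Oc1cc(O)c(C(=O)c2ccccc2)c(O)c1 | intermediate
4 | 5-benzylidene-2,2-dimethyl-1,3-dioxane-4,6-dione (benzylidene Meldrum's acid) | CC1(C)OC(=O)C(=Cc2ccccc2)C(=O)O1 | starting material
5 | 5-{[3-benzoyl-2,4-dihydroxy-6-(2-methylbut-3-en-2-yloxy)phenyl](phenyl)methyl}-2,2-dimethyl-1,3-dioxane-4,6-dione (Michael adduct; benzylic centre racemic and labile) | CC1(C)OC(=O)C(C(c2ccccc2)c2c(O)c(C(=O)c3ccccc3)c(O)cc2OC(C)(C)C=C)C(=O)O1 | intermediate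
6 | (4R)-8-benzoyl-7-hydroxy-5-(2-methylbut-3-en-2-yloxy)-2-oxo-4-phenylchromane-3-carboxylic acid (lactone acid; mixture of C3 epimers) | C=CC(C)(C)Oc1cc(O)c(C(=O)c2ccccc2)c2c1[C@@H](c1ccccc1)C(C(=O)O)C(=O)O2 | intermediate
7 | (R)-8-benzoyl-7-hydroxy-5-(2-methylbut-3-en-2-yloxy)-4-phenylchroman-2-one | C=CC(C)(C)Oc1cc(O)c(C(=O)c2ccccc2)c2c1[C@@H](c1ccccc1)CC(=O)O2 | intermediate
8 | (R)-8-benzoyl-5,7-dihydroxy-6-(3-methylbut-2-en-1-yl)-4-phenylchroman-2-one | CC(C)=CCc1c(O)c(C(=O)c2ccccc2)c2c(c1O)[C@@H](c1ccccc1)CC(=O)O2 | target

**Step count and risks**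

Total steps: 3. Longest linear sequence: 3 (1 → 3 → 7 → 8).

Most likely to fail, in this order:

Step 2 (the new lactonization). Racemisation of 5 may be slower than ring closure, or the catalyst may discriminate poorly, so the ee could be low. A second addition of 4 at C6 is held back by using 3 in excess. The fallback uses known chemistry, sets out from 3 and 4 and comes back at 7. Heat 3 and 4 in pyridine at 60 °C, the established amine-mediated annulation of electron-rich phenols with alkylidene Meldrum's acids. This passes through adduct 5 and the racemic lactone acid F1 and gives the racemic ether lactone F2, with the same blocked-oxygen regiocontrol. The enantiomers of F2 are separated by preparative HPLC on an amylose tris(3,5-dimethylphenylcarbamate) phase; the (R)-enantiomer is 7 and is carried into step 3.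

Step 3 (Claisen rearrangement). Loss of isoprene from the tertiary allyl ether can compete with the [3,3] shift. The fallback sets out from 7 and comes back at 8. The tertiary allyl group is removed with Pd(PPh3)4, HCO2H and Et3N in THF at 20 °C to give (R)-8-benzoyl-5,7-dihydroxy-4-phenylchroman-2-one F3. Its only free ring carbon, C6, is then prenylated with 1-bromo-3-methylbut-2-ene and DBU in THF at 0 °C. These non-nucleophilic conditions keep the lactone closed, so its position is not scrambled.

Step 1 (site-selective O-allylation). Allylation at ring carbon, double allylation, or isomerisation to the linear prenyl ether may lower the yield. The fallback sets out from 1 and comes back at 3. The para hydroxyl is alkylated with 3-chloro-3-methylbut-1-yne (K2CO3, catalytic potassium iodide, acetone, 55 °C) to give [2,6-dihydroxy-4-(2-methylbut-3-yn-2-yloxy)phenyl](phenyl)methanone F4. The alkyne is then semi-hydrogenated (H2, 1 atm, Pd on CaCO3 poisoned with Pb(OAc)2, quinoline, EtOAc, 20 °C) to 3.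

**Further compounds**

F1 | step 2 | racemic 8-benzoyl-7-hydroxy-5-(2-methylbut-3-en-2-yloxy)-2-oxo-4-phenylchromane-3-carboxylic acid | C=CC(C)(C)Oc1cc(O)c(C(=O)c2ccccc2)c2c1C(c1ccccc1)C(C(=O)O)C(=O)O2
F2 | step 2 | racemic 8-benzoyl-7-hydroxy-5-(2-methylbut-3-en-2-yloxy)-4-phenylchroman-2-one | C=CC(C)(C)Oc1cc(O)c(C(=O)c2ccccc2)c2c1C(c1ccccc1)CC(=O)O2
F3 | step 3 | (R)-8-benzoyl-5,7-dihydroxy-4-phenylchroman-2-one | Oc1cc(O)c(C(=O)c2ccccc2)c2c1[C@@H](c1ccccc1)CC(=O)O2
F4 | step 1 | [2,6-dihydroxy-4-(2-methylbut-3-yn-2-yloxy)phenyl](phenyl)methanone | C#CC(C)(C)Oc1cc(O)c(C(=O)c2ccccc2)c(O)c1
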